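I began with the end state.

| flask | starting complex | incoming ligand | time |
|---|---|---|---|
| dawn | 0.062 M | 2.00 equiv | 1.0 min |
| spring | 0.062 M | 4.00 equiv | 1.0 min |

    starting complex + incoming ligand ⇌ leaving ligand + complex with one exchanged (K1 = 0.64, k1 = 0.24 M⁻¹ s⁻¹)
    complex with one exchanged + incoming ligand ⇌ leaving ligand + complex with two exchanged (K2 = 0.27, k2 = 0.031 M⁻¹ s⁻¹)
    starting complex + complex with one exchanged → side product (k3 = 0.17 M⁻¹ s⁻¹)

- a species is counted by the starting complex in it: one side product counts as two
- run time (dawn): 1.0 min

- which of these there is most of at the end, counted by the starting complex in it, dawn (complex with one exchanged / complex with two exchanged / starting complex / side product)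
- which of these there is most of at the end, counted by the starting complex in it, spring (complex with one exchanged / complex with two exchanged / starting complex / side product)
- amount of the one of these that there is most of at the end, in percent of the starting complex charged, dawn
- amount of the one of these that there is most of at the end, in percent of the starting complex charged, spring

The first step has an equilibrium constant of 0.64, below one, so it looked uphill, yet at dawn it allowed 59.9% of the charge to stand exchanged. That figure is the ceiling: the fraction of the charge held as complex with one exchanged once the first step, running by itself, has reached equilibrium. Each side of that step has two partners, so the concentration cancels and the ceiling follows from the constant and the equivalents. The contradiction cleared at dawn because free incoming ligand outnumbers leaving ligand 2.34 to one at the ceiling, which lifts the ratio of exchanged to starting complex to 1.50.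

Then I asked how fast. Integrating the first step at dawn gave an approach constant of 3.28 min⁻¹. Taking the dawn flask as standing at the ceiling, and counting the second step forward only, I gave the second and third steps together a pseudo-first-order loss constant for complex with one exchanged of 0.415 min⁻¹. Multiplying the ceiling by the fraction of the approach made and the fraction surviving the loss, I committed to 38.1% at dawn. In spring the ceiling was 73.9%, the approach constant 5.21 min⁻¹ and the loss constant 0.541 min⁻¹, which gave 42.7%. I expected complex with one exchanged to lead in both flasks.

The forecast named complex with one exchanged at dawn and complex with one exchanged in spring, with 42% (37% to 47%) and 47% (41% to 53%), both above my figures, on the ground that “The first exchange is fast enough to get close to its equilibrium well within the minute”.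

The flask gave complex with one exchanged at 40.5% at dawn and complex with one exchanged at 46.6% in spring. At dawn 33.8% remained as starting complex, and the leader stood at 67.6% of its ceiling. A neighbouring flask, dawn's recipe at 0.025 M of starting complex, keeps the ceiling of 59.9%, while my approach and loss constants, which are reckoned with the concentration as a factor, shrink in proportion to it, so the same reckoning gives 37.2%. That neighbouring flask held 36.6% of complex with one exchanged, less than its 53.8% of starting complex.

The constants are made up; the result is computed.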